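The grey run is your yardstick for the red flask: its charge of 32.0 mM starting material lies nearer red's 26.0 mM than amber's 80.0 mM does.

| flask | starting material | catalyst | time |
|---|---|---|---|
| amber | 80.0 mM | 8.00 mM |  |
| grey | 32.0 mM | 8.00 mM |  |
| violet | 120 mM | 8.00 mM |  |
| red | 26.0 mM | 4.00 mM | 7.5 h |

| run | time / h | [target] / mM |
|---|---|---|
| amber run | 0.57 | 1.1 |
| amber run | 1.7 | 11.2 |
| amber run | 3.3 | 25.9 |
| amber run | 5.2 | 37.5 |
| amber run | 7.5 | 42.4 |
| grey run | 0.57 | 0.4 |
| grey run | 1.7 | 8.0 |
| grey run | 3.3 | 15.4 |
| grey run | 5.2 | 19.2 |
| grey run | 7.5 | 20.1 |
| violet run | 0.57 | 1.2 |
| violet run | 1.7 | 9.9 |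
| violet run | 3.3 | 25.6 |
| violet run | 5.2 | 43.9 |
| violet run | 7.5 | 53.3 |

(standard deviation of a reading: 0.6 mM)

1. how the opening rate goes with [starting material] round the charge of the amber run: the exponent of the rate at two percent of starting material gone to target (one fixed amount of target, the same in the runs compared)
2. target in the red run at 7.5 h, as a share of the starting material charged

- Overall: starting material -> target, with catalyst as catalyst.
- Constant volume, constant temperature.
- Readings of a species count what is bound in complexes too.
- An order is taken over about fifteen percent of the charge, up and down.

Keep one number: 2.51 is the grey run's turnover count n (the turnover number), the target made by 7.5 h per catalyst charged. Red's charge allows 6.50 turnovers; now take pace, counted per catalyst. Grey's stretch from 0.57 h to 1.7 h runs at 0.841 /h per catalyst. Held from 0.57 h to 7.5 h, that pace would bring red to 89.6 % of its charge.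

Grey did not hold that pace, and you expect red to slow too, so you tighten the top to grey's own count: n of 2.51 on red's 4.00 mM of catalyst gives 38.7 %. The floor is a guess about catalyst, since amber, grey and violet share a charge of 8.00 mM. If the rate went with the square of catalyst, red, with half of grey's catalyst, would work at half the pace per catalyst, giving 19.3 %. You commit to the middle, 29.0 %.

For the order, amber and violet at 3.3 h read 25.9 mM and 25.6 mM, apart by less than the scatter of 0.6 mM, so you take it as near zero.

The forecast, “assuming first order in catalyst”, gives 46 % and an order of 0, above your top and below your loose ceiling.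

The flask gives 31.4 % and an order of −0.043.

    active catalyst + starting material ⇌ catalyst-substrate complex, settled at all times (18.40 /M)
    catalyst-substrate complex + active catalyst → target + 2 active catalyst (673.2 /M/h)
    starting material → decomposed substrate (0.1937 /h)
    catalyst → active catalyst (1.876 /h)

Where equal target has been made, the violet run goes at 0.96 of the amber run's rate. Red's share is a count of 2.04 turnovers, fewer than grey's 2.51. Red's share stands above your floor and below your top. At 7.5 h the amber run reads 5.30 turnovers.

(The numbers in the tables are simulated on assumed constants; the scatter is artificial.)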